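**Plan**

- Cuts: (a) the four O–Si bonds; (b) the C2'–C1'' bond between ring B and the geranyl chain, back to an aryl iodide and geranyl bromide; (c) together, C2–C3 and C4–C4a of ring C, back to an O-aryl oxocarbenium ion and a terminal ynamide as the C3–C4 unit; (d) O1–C2, back to a ring A phenol and a ring B aldehyde.
- Forward: rings A and B are joined through O1–C2 as an O-aryl O-pivaloyl acetal, ring C is then closed in one catalytic operation, the geranyl chain is joined to C2' afterwards by a zinc/palladium allylation, and the silyl ethers are removed last.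
- Enabling feature: O1 links C8a of the phloroglucinol ring A, whose C4a is ortho to O1 and ortho/para to O5 and O7, to C2, which is benzylic to ring B and para to O4'. Ionisation at C2 therefore gives a stabilised cationic 2-oxadiene C4a=C8a–O1(+)=C2 that takes up the two carbons C3–C4 across its ends.
- Stereochemistry: C2 (S), the only stereocentre, is set in the key step by the chiral counteranion of the acid catalyst; the E geometry of C2''=C3'' comes with geranyl bromide and is kept in the coupling.
- Helpers: pivalate (leaving group at C2), the N-methyl-tosylamido group (brings C4 in at the ketone level, hydrolysed in the same flask) and iodine at C2' (placeholder for the geranyl chain, which must not be present while C2 is cationic).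

Key step: step 5

Assumption: the sense of induction of the acid catalyst cannot be predicted with certainty; the enantiomer of the catalyst that gives the 2S product is used in step 5.

**Step 1**
Reactants: 1 3-hydroxy-2-iodo-4-methoxybenzaldehyde (2-iodoisovanillin)
Product: 2 3,4-dihydroxy-2-iodobenzaldehyde
Conditions: BBr3 (3 equiv), CH2Cl2, −78 °C to 25 °C; then H2O
Reagents that add atoms: none
Why: Lewis-acid cleavage of an aryl methyl ether with BBr3 is routine for isovanillin-type aldehydes, and the aldehyde and the aryl iodide should survive at low temperature.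

**Step 2**
Reactants: 2 3,4-dihydroxy-2-iodobenzaldehyde
Product: 3 3,4-bis(tert-butyldimethylsilyloxy)-2-iodobenzaldehyde (TBS = tert-butyldimethylsilyl)
Conditions: TBSCl (2.4 equiv), imidazole, DMF, 25 °C
Reagents that add atoms: tert-butyldimethylsilyl chloride, CC(C)(C)[Si](C)(C)Cl
Why: Standard silyl ether formation on a catechol; silyl groups are chosen because they survive the acid-catalysed key step and the zinc chemistry and can be removed at the end without base or strong acid.

**Step 3**
Reactants: 4 benzene-1,3,5-triol (phloroglucinol)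
Product: 5 3,5-bis(tert-butyldimethylsilyloxy)phenol
Conditions: TBSCl (2.0 equiv), imidazole, DMF, 0 °C
Reagents that add atoms: tert-butyldimethylsilyl chloride, CC(C)(C)[Si](C)(C)Cl
Why: Silyl ether formation on a symmetrical triol should give the bis-ether as the main part of a statistical mixture, from which it is separated by chromatography while the mono- and tris-ethers are recycled.

**Step 4**
Reactants: 3 3,4-bis(TBSO)-2-iodobenzaldehyde; 5 3,5-bis(TBSO)phenol
Product: 7 [3,5-bis(TBSO)phenoxy][3,4-bis(TBSO)-2-iodophenyl]methyl 2,2-dimethylpropanoate (racemic), via chloro ester 6 (not isolated)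
Conditions: PivCl (1.1 equiv), ZnCl2 (2 mol %), CH2Cl2, 0 to 25 °C; then 5, iPr2NEt, −20 to 25 °C
Reagents that add atoms: pivaloyl chloride, CC(C)(C)C(Cl)=O
Why: ZnCl2-catalysed addition of an acyl chloride to an aldehyde gives the α-chloroalkyl ester, which O-alkylates the phenol under amine base in the same way as acyloxymethyl or methoxymethyl chlorides do; the hindered pivaloyl carbonyl disfavours acyl transfer, and the racemic acetal carbon is of no consequence because it becomes planar in step 5.

**Step 5**
Reactants: 7 [3,5-bis(TBSO)phenoxy][3,4-bis(TBSO)-2-iodophenyl]methyl 2,2-dimethylpropanoate; 8 N-ethynyl-N,4-dimethylbenzenesulfonamide (N-ethynyl-N-methyl-p-toluenesulfonamide)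
Product: 10 (S)-2-[3,4-bis(TBSO)-2-iodophenyl]-5,7-bis(TBSO)chroman-4-one, via chromenyl sulfonamide 9 (not isolated)
Conditions: 8 (2 equiv), chiral imidodiphosphorimidate acid (ArBINOL)P(=NTf)–N=P(NHTf)(ArBINOL), Ar = 3,5-(CF3)2C6H3 at the 3,3'-positions of each BINOL (5 mol %, enantiomer giving (S)-10), toluene, −60 °C; then THF, 2 M HCl (aq), 0 to 25 °C
Reagents that add atoms: water, O
Why: Proposed new method: the chiral acid protonates the pivalate of 7, pivalic acid leaves and the O-aryl oxocarbenium ion (a cationic 2-oxadiene, C4a=C8a–O1(+)=C2) is held as a contact ion pair with the chiral anion; the terminal carbon of ynamide 8 adds to C2 (bond C2–C3) to give a keteniminium ion, whose sp carbon is attacked by C4a of ring A (bond C4–C4a), and loss of the C4a proton returns the acid and gives enamide 9, which aqueous HCl hydrolyses in the same flask to ketone 10. The closest known reaction types are the Lewis-acid-promoted oxa-Povarov [4+2] reaction of O-aryl oxocarbenium ions with alkenes, the chiral-phosphoric-acid-catalysed aza-Povarov reaction, counteranion-directed enantioselective additions to oxocarbenium ions and keteniminium Friedel–Crafts cyclisations; their union on an acyclic O-aryl oxocarbenium ion and an ynamide has not been shown. Ring C closes in a stepwise polar [4+2] manner, the second bond by a six-membered Friedel–Crafts closure that is 6-endo-dig with respect to the former triple bond. C2, the only new stereocentre, is set in the first C–C bond formation, in which the confined chiral anion covers one face of the planar oxocarbenium ion so that 8 adds to the Si face (O1 > C1' > H) and gives the 2S configuration. The step needs ionisation towards the O-aryl oxocarbenium ion (secured by pivalate being a far better leaving group than the aryloxide), attack of 8 through its terminal carbon (secured by the nitrogen lone pair, which also leaves C4 at the ketone oxidation level) and closure at carbon (secured by C4a lying ortho to O1 and ortho and para to the two silyloxy groups, the two ortho positions being equivalent); the bulky silyl ethers hinder intermolecular Friedel–Crafts alkylation, and iodine at C2' stands in for the geranyl chain, whose C2''=C3'' alkene would capture the cation in a Prins cyclisation.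

**Step 6**
Reactants: 10 (S)-2-[3,4-bis(TBSO)-2-iodophenyl]-5,7-bis(TBSO)chroman-4-one; 11 geranyl bromide, (2E)-1-bromo-3,7-dimethylocta-2,6-diene
Product: 13 (S)-2-{3,4-bis(TBSO)-2-[(2E)-3,7-dimethylocta-2,6-dien-1-yl]phenyl}-5,7-bis(TBSO)chroman-4-one, via arylzinc iodide 12 (not isolated)
Conditions: Zn dust (activated), LiCl, THF, 50 °C; then 11, Pd(PPh3)4 (5 mol %), THF, 25 °C
Reagents that add atoms: none
Why: Direct insertion of LiCl-activated zinc into the aryl iodide gives an arylzinc that is neither basic nor nucleophilic towards the ketone or the C2 stereocentre, and Negishi-type palladium-catalysed allylation should deliver the aryl group to the unsubstituted terminus of the η3-geranyl palladium complex with retention of the E geometry.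

**Step 7**
Reactants: 13 (S)-2-{3,4-bis(TBSO)-2-[(2E)-3,7-dimethylocta-2,6-dien-1-yl]phenyl}-5,7-bis(TBSO)chroman-4-one
Product: 14 nymphaeol B
Conditions: KHF2, MeOH, 25 °C
Reagents that add atoms: none
Why: Fluoride cleavage of phenolic silyl ethers under weakly acidic buffered conditions should avoid both the base-induced ring opening of the flavanone to the chalcone, which would racemise C2, and the acid-induced cyclisation of the geranyl chain onto the 3'-hydroxyl.

**Compound list**

1 | 3-hydroxy-2-iodo-4-methoxybenzaldehyde | COc1ccc(C=O)c(I)c1O | starting material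
2 | 3,4-dihydroxy-2-iodobenzaldehyde | O=Cc1ccc(O)c(O)c1I | intermediate
3 | 3,4-bis(tert-butyldimethylsilyloxy)-2-iodobenzaldehyde | O=Cc1ccc(O[Si](C)(C)C(C)(C)C)c(O[Si](C)(C)C(C)(C)C)c1I | intermediate
4 | benzene-1,3,5-triol (phloroglucinol) | Oc1cc(O)cc(O)c1 | starting material
5 | 3,5-bis(tert-butyldimethylsilyloxy)phenol | Oc1cc(O[Si](C)(C)C(C)(C)C)cc(O[Si](C)(C)C(C)(C)C)c1 | intermediate
6 | chloro[3,4-bis(tert-butyldimethylsilyloxy)-2-iodophenyl]methyl 2,2-dimethylpropanoate (racemic, not isolated) | CC(C)(C)C(=O)OC(Cl)c1ccc(O[Si](C)(C)C(C)(C)C)c(O[Si](C)(C)C(C)(C)C)c1I | intermediate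
7 | [3,5-bis(tert-butyldimethylsilyloxy)phenoxy][3,4-bis(tert-butyldimethylsilyloxy)-2-iodophenyl]methyl 2,2-dimethylpropanoate (racemic) | CC(C)(C)C(=O)OC(Oc1cc(O[Si](C)(C)C(C)(C)C)cc(O[Si](C)(C)C(C)(C)C)c1)c1ccc(O[Si](C)(C)C(C)(C)C)c(O[Si](C)(C)C(C)(C)C)c1I | intermediate
8 | N-ethynyl-N,4-dimethylbenzenesulfonamide | C#CN(C)S(=O)(=O)c1ccc(C)cc1 | starting material
9 | (S)-N-{2-[3,4-bis(tert-butyldimethylsilyloxy)-2-iodophenyl]-5,7-bis(tert-butyldimethylsilyloxy)-2H-chromen-4-yl}-N,4-dimethylbenzenesulfonamide (not isolated) | Ic1c([C@@H]2C=C(N(C)S(=O)(=O)c3ccc(C)cc3)c3c(O[Si](C)(C)C(C)(C)C)cc(O[Si](C)(C)C(C)(C)C)cc3O2)ccc(O[Si](C)(C)C(C)(C)C)c1O[Si](C)(C)C(C)(C)C | intermediate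
10 | (S)-2-[3,4-bis(tert-butyldimethylsilyloxy)-2-iodophenyl]-5,7-bis(tert-butyldimethylsilyloxy)chroman-4-one | Ic1c([C@@H]2CC(=O)c3c(O[Si](C)(C)C(C)(C)C)cc(O[Si](C)(C)C(C)(C)C)cc3O2)ccc(O[Si](C)(C)C(C)(C)C)c1O[Si](C)(C)C(C)(C)C | intermediate
11 | geranyl bromide, (2E)-1-bromo-3,7-dimethylocta-2,6-diene | CC(C)=CCC/C(C)=C/CBr | starting material
12 | {2,3-bis(tert-butyldimethylsilyloxy)-6-[(2S)-5,7-bis(tert-butyldimethylsilyloxy)-4-oxochroman-2-yl]phenyl}zinc iodide (not isolated) | I[Zn]c1c([C@@H]2CC(=O)c3c(O[Si](C)(C)C(C)(C)C)cc(O[Si](C)(C)C(C)(C)C)cc3O2)ccc(O[Si](C)(C)C(C)(C)C)c1O[Si](C)(C)C(C)(C)C | intermediate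
13 | (S)-2-{3,4-bis(tert-butyldimethylsilyloxy)-2-[(2E)-3,7-dimethylocta-2,6-dien-1-yl]phenyl}-5,7-bis(tert-butyldimethylsilyloxy)chroman-4-one | CC(C)=CCC/C(C)=C/Cc1c([C@@H]2CC(=O)c3c(O[Si](C)(C)C(C)(C)C)cc(O[Si](C)(C)C(C)(C)C)cc3O2)ccc(O[Si](C)(C)C(C)(C)C)c1O[Si](C)(C)C(C)(C)C | intermediate
14 | nymphaeol B, (S)-2-{2-[(2E)-3,7-dimethylocta-2,6-dien-1-yl]-3,4-dihydroxyphenyl}-5,7-dihydroxychroman-4-one | CC(C)=CCC/C(C)=C/Cc1c([C@@H]2CC(=O)c3c(O)cc(O)cc3O2)ccc(O)c1O | target

**Step count**

Total steps: 7. Longest linear sequence: 6 (steps 1, 2, 4, 5, 6, 7; step 3 makes the ring A branch).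

**Steps most likely to fail**

Step 5 (proposed new method). What may go wrong: insufficient facial discrimination in the oxocarbenium/anion pair, loss of turnover because the acid is spent in protonating the ynamide, or intermolecular Friedel–Crafts alkylation of ring A after ionisation. The fallback uses known chemistry, sets out from 3 and comes back at 10. Commercial 2,4,6-trihydroxyacetophenone is silylated at the two hydroxyls that are not held in the hydrogen bond to the carbonyl (TBSCl, imidazole) to give 1-[2-hydroxy-4,6-bis(tert-butyldimethylsilyloxy)phenyl]ethanone F1. Its dianion (LiN(SiMe3)2, THF, −78 °C) is added to aldehyde 3 to give the racemic aldol 3-[3,4-bis(TBSO)-2-iodophenyl]-3-hydroxy-1-[2-hydroxy-4,6-bis(TBSO)phenyl]propan-1-one F2. An intramolecular Mitsunobu etherification (PPh3, DIAD, THF) closes ring C at O1–C2 and gives the racemic chromanone F3. Preparative chromatography on a chiral stationary phase separates the enantiomers, and the 2S enantiomer is 10. In this fallback ring C is closed by C–O bond formation and the stereocentre is obtained by resolution.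

Step 4. What may go wrong: an unfavourable addition equilibrium between the electron-rich aldehyde and the acyl chloride, loss of a silyl ether under acyl chloride and Lewis acid, or C-alkylation of the phenol in place of O-alkylation. The fallback sets out from 3 and comes back at 7. Reduction (NaBH4, THF/EtOH, 0 °C) gives [3,4-bis(TBSO)-2-iodophenyl]methanol F4. Mitsunobu etherification with 5 (PPh3, DIAD, THF) gives the aryl benzyl ether 1-{[3,4-bis(TBSO)-2-iodophenyl]methoxy}-3,5-bis(TBSO)benzene F5. Oxidative acyloxylation of the benzylic ether C–H bond (DDQ, one equivalent, pivalic acid, CH2Cl2), by hydride abstraction and capture of the oxocarbenium ion by pivalate, gives 7. Here the O1–C2 bond is made by substitution at a benzylic carbon and the leaving group is put in afterwards by oxidation.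

Step 6. What may go wrong: slow zinc insertion into the hindered, electron-rich aryl iodide with competing protodeiodination, or partial E/Z isomerisation and branched coupling in the allyl transfer. The fallback sets out from 10 and comes back at 13. The ketone is taken out of play by reduction (NaBH4, MeOH/THF, 0 °C), which should give mainly the 2,4-cis alcohol (2S,4S)-2-[3,4-bis(TBSO)-2-iodophenyl]-5,7-bis(TBSO)chroman-4-ol F6; the C4 configuration is of no consequence. Deprotonation and iodine–magnesium exchange (iPrMgCl·LiCl, two equivalents, THF, −20 °C), transmetalation to copper (CuBr·SMe2) and SN2 allylation with geranyl bromide 11 give (2S,4S)-2-{3,4-bis(TBSO)-2-[(2E)-3,7-dimethylocta-2,6-dien-1-yl]phenyl}-5,7-bis(TBSO)chroman-4-ol F7. Oxidation (Dess–Martin periodinane, NaHCO3, CH2Cl2) restores the ketone and gives 13. The aryl nucleophile is here a magnesium/copper reagent made by halogen–metal exchange, and no palladium allyl complex is involved.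

**Further compounds**

F1 | step 5 | 1-[2-hydroxy-4,6-bis(tert-butyldimethylsilyloxy)phenyl]ethanone | CC(=O)c1c(O)cc(O[Si](C)(C)C(C)(C)C)cc1O[Si](C)(C)C(C)(C)C
F2 | step 5 | 3-[3,4-bis(tert-butyldimethylsilyloxy)-2-iodophenyl]-3-hydroxy-1-[2-hydroxy-4,6-bis(tert-butyldimethylsilyloxy)phenyl]propan-1-one (racemic) | OC(CC(=O)c1c(O)cc(O[Si](C)(C)C(C)(C)C)cc1O[Si](C)(C)C(C)(C)C)c1ccc(O[Si](C)(C)C(C)(C)C)c(O[Si](C)(C)C(C)(C)C)c1I
F3 | step 5 | 2-[3,4-bis(tert-butyldimethylsilyloxy)-2-iodophenyl]-5,7-bis(tert-butyldimethylsilyloxy)chroman-4-one (racemic) | Ic1c(C2CC(=O)c3c(O[Si](C)(C)C(C)(C)C)cc(O[Si](C)(C)C(C)(C)C)cc3O2)ccc(O[Si](C)(C)C(C)(C)C)c1O[Si](C)(C)C(C)(C)C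
F4 | step 4 | [3,4-bis(tert-butyldimethylsilyloxy)-2-iodophenyl]methanol | OCc1ccc(O[Si](C)(C)C(C)(C)C)c(O[Si](C)(C)C(C)(C)C)c1I
F5 | step 4 | 1-{[3,4-bis(tert-butyldimethylsilyloxy)-2-iodophenyl]methoxy}-3,5-bis(tert-butyldimethylsilyloxy)benzene | Ic1c(COc2cc(O[Si](C)(C)C(C)(C)C)cc(O[Si](C)(C)C(C)(C)C)c2)ccc(O[Si](C)(C)C(C)(C)C)c1O[Si](C)(C)C(C)(C)C
F6 | step 6 | (2S,4S)-2-[3,4-bis(tert-butyldimethylsilyloxy)-2-iodophenyl]-5,7-bis(tert-butyldimethylsilyloxy)chroman-4-ol | Ic1c([C@@H]2C[C@H](O)c3c(O[Si](C)(C)C(C)(C)C)cc(O[Si](C)(C)C(C)(C)C)cc3O2)ccc(O[Si](C)(C)C(C)(C)C)c1O[Si](C)(C)C(C)(C)C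
F7 | step 6 | (2S,4S)-2-{3,4-bis(tert-butyldimethylsilyloxy)-2-[(2E)-3,7-dimethylocta-2,6-dien-1-yl]phenyl}-5,7-bis(tert-butyldimethylsilyloxy)chroman-4-ol | CC(C)=CCC/C(C)=C/Cc1c([C@@H]2C[C@H](O)c3c(O[Si](C)(C)C(C)(C)C)cc(O[Si](C)(C)C(C)(C)C)cc3O2)ccc(O[Si](C)(C)C(C)(C)C)c1O[Si](C)(C)C(C)(C)C
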